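**Retrosynthetic overview**
- Target ⇒ its nonamethyl ether, which keeps one free OH on ring C. All methyl groups are removed in the last step.
- Key disconnection: the C–D biaryl bond, which joins two phloroglucinol carbons that are both natively nucleophilic. Ring D is polarity-reversed to an aryl cation equivalent, an aryllead triacetate made in the flask from 1,3,5-trimethoxybenzene. It is delivered to the free carbon ortho to the ring C phenol.
- Both diaryl ether bonds come from one bromide, 2-bromo-3,5-dimethoxybenzaldehyde, used twice. Its CHO group first activates the C–Br bond for O-arylation and is then converted into the next phenol OH.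
- No ring is built. All four benzene rings are bought and joined in the order A–B, B–C, C–D.

Ring labels: A is the terminal 3,5-dioxyphenoxy ring. B is the middle ring. C is the ether-bearing ring of the biaryl. D is the 2,4,6-trioxyphenyl ring.

Assumption: the target has no stereocentre and no stereogenic axis, because ring D is symmetric about the biaryl bond. It is therefore achiral and there is no configuration to set.

**Step 1**
Reactants: 1 3,5-dimethoxyphenol; 2 2-bromo-3,5-dimethoxybenzaldehyde
Product: 3 2-(3,5-dimethoxyphenoxy)-3,5-dimethoxybenzaldehyde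
Conditions: CuI (10 mol %), picolinic acid (20 mol %), K3PO4 (2 equiv), DMSO, 90 °C, Ar
Reagents that add atoms: none
Why: Ullmann-type copper-catalysed diaryl ether synthesis, in which the ortho formyl group withdraws electrons from and pre-coordinates copper to the hindered C–Br bond so that it couples with the unhindered phenol; no stereocentre is formed.

**Step 2**
Reactants: 3 2-(3,5-dimethoxyphenoxy)-3,5-dimethoxybenzaldehyde
Product: 5 2-(3,5-dimethoxyphenoxy)-3,5-dimethoxyphenol, via aryl formate 4 (not isolated)
Conditions: mCPBA (1.4 equiv), CH2Cl2, 0 °C to rt; crude formate, then K2CO3 (cat.), MeOH, rt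
Reagents that add atoms: 3-chloroperoxybenzoic acid (mCPBA), OOC(=O)c1cccc(Cl)c1
Why: Baeyer–Villiger oxidation, in which the ortho aryloxy donor makes aryl migration faster than hydride migration in the Criegee adduct, and mild methanolysis of the formate frees the phenol without touching any ether; no stereocentre is formed.

**Step 3**
Reactants: 5 2-(3,5-dimethoxyphenoxy)-3,5-dimethoxyphenol; 2 2-bromo-3,5-dimethoxybenzaldehyde (1.3 equiv)
Product: 6 2-[2-(3,5-dimethoxyphenoxy)-3,5-dimethoxyphenoxy]-3,5-dimethoxybenzaldehyde
Conditions: CuI (15 mol %), picolinic acid (30 mol %), K3PO4 (2 equiv), DMSO, 100 °C, Ar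
Reagents that add atoms: none
Why: second Ullmann-type O-arylation with the same formyl-activated bromide, in which the phenol carries only one ortho substituent and so stays within the scope of hindered copper couplings; no stereocentre is formed.

**Step 4**
Reactants: 6 2-[2-(3,5-dimethoxyphenoxy)-3,5-dimethoxyphenoxy]-3,5-dimethoxybenzaldehyde
Product: 8 2-[2-(3,5-dimethoxyphenoxy)-3,5-dimethoxyphenoxy]-3,5-dimethoxyphenol, via aryl formate 7 (not isolated)
Conditions: mCPBA (1.4 equiv), CH2Cl2, 0 °C to rt; crude formate, then K2CO3 (cat.), MeOH, rt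
Reagents that add atoms: 3-chloroperoxybenzoic acid (mCPBA), OOC(=O)c1cccc(Cl)c1
Why: Baeyer–Villiger oxidation and formate methanolysis as in step 2, which leaves the only free OH of the trimer on ring C, next to the carbon that must be arylated; no stereocentre is formed.

**Step 5 (key step)**
Reactants: 8 2-[2-(3,5-dimethoxyphenoxy)-3,5-dimethoxyphenoxy]-3,5-dimethoxyphenol (1.0 equiv); 9 1,3,5-trimethoxybenzene (1.3 equiv)
Product: 11 3-[2-(3,5-dimethoxyphenoxy)-3,5-dimethoxyphenoxy]-2',4,4',6,6'-pentamethoxy-[1,1'-biphenyl]-2-ol, via 2,4,6-trimethoxyphenyllead triacetate 10 (not isolated)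
Conditions: 9, Pb(OAc)4 (1.2 equiv), CHCl3, rt, dark, until no Pb(OAc)4 is left; then 8, pyridine (4 equiv), CHCl3, 40 to 60 °C
Reagents that add atoms: lead tetraacetate, CC(=O)O[Pb](OC(C)=O)(OC(C)=O)OC(C)=O (supplies the Pb and three acetates of intermediate 10; none of its atoms remain in 11)
Why: Pinhey–Barton arylation, in which electrophilic plumbation turns a natively nucleophilic C–H carbon of 9 into an aryl cation equivalent on tetravalent lead, phenol 8 replaces an acetate on lead, ligand coupling with reduction to divalent lead delivers the aryl group to the only unsubstituted carbon ortho to the OH (the other ortho carbon bears the bulky aryloxy group and would have to become quaternary), and tautomerisation restores the phenol; no stereocentre or stable axis arises.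

**Step 6**
Reactants: 11 3-[2-(3,5-dimethoxyphenoxy)-3,5-dimethoxyphenoxy]-2',4,4',6,6'-pentamethoxy-[1,1'-biphenyl]-2-ol
Product: 12 3-[2-(3,5-dihydroxyphenoxy)-3,5-dihydroxyphenoxy]-[1,1'-biphenyl]-2,2',4,4',6,6'-hexol (target, achiral)
Conditions: BBr3 (20 equiv, 1 M in CH2Cl2), CH2Cl2, −78 °C to rt, 24 h; then H2O, 0 °C; work-up and Sephadex LH-20 under Ar
Reagents that add atoms: none
Why: Lewis-acid aryl methyl ether cleavage, in which bromide attacks the methyl carbon of each boron-complexed methoxy group (SN2), a path closed to the aryl–O–aryl and aryl–aryl bonds, and staying at or below rt avoids dehydration of the 2,2'-dihydroxybiaryl to a dibenzofuran; no stereocentre is involved.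

**Compound list**
1 | 3,5-dimethoxyphenol | COc1cc(O)cc(OC)c1 | starting material
2 | 2-bromo-3,5-dimethoxybenzaldehyde | COc1cc(C=O)c(Br)c(OC)c1 | starting material
3 | 2-(3,5-dimethoxyphenoxy)-3,5-dimethoxybenzaldehyde | COc1cc(OC)cc(Oc2c(C=O)cc(OC)cc2OC)c1 | intermediate
4 | 2-(3,5-dimethoxyphenoxy)-3,5-dimethoxyphenyl formate (not isolated) | COc1cc(OC)cc(Oc2c(OC=O)cc(OC)cc2OC)c1 | intermediate
5 | 2-(3,5-dimethoxyphenoxy)-3,5-dimethoxyphenol | COc1cc(OC)cc(Oc2c(O)cc(OC)cc2OC)c1 | intermediate
6 | 2-[2-(3,5-dimethoxyphenoxy)-3,5-dimethoxyphenoxy]-3,5-dimethoxybenzaldehyde | COc1cc(OC)cc(Oc2c(OC)cc(OC)cc2Oc2c(C=O)cc(OC)cc2OC)c1 | intermediate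
7 | 2-[2-(3,5-dimethoxyphenoxy)-3,5-dimethoxyphenoxy]-3,5-dimethoxyphenyl formate (not isolated) | COc1cc(OC)cc(Oc2c(OC)cc(OC)cc2Oc2c(OC=O)cc(OC)cc2OC)c1 | intermediate
8 | 2-[2-(3,5-dimethoxyphenoxy)-3,5-dimethoxyphenoxy]-3,5-dimethoxyphenol | COc1cc(OC)cc(Oc2c(OC)cc(OC)cc2Oc2c(O)cc(OC)cc2OC)c1 | intermediate
9 | 1,3,5-trimethoxybenzene | COc1cc(OC)cc(OC)c1 | starting material
10 | 2,4,6-trimethoxyphenyllead triacetate (not isolated) | COc1cc(OC)c([Pb](OC(C)=O)(OC(C)=O)OC(C)=O)c(OC)c1 | intermediate
11 | 3-[2-(3,5-dimethoxyphenoxy)-3,5-dimethoxyphenoxy]-2',4,4',6,6'-pentamethoxy-[1,1'-biphenyl]-2-ol | COc1cc(OC)cc(Oc2c(OC)cc(OC)cc2Oc2c(O)c(-c3c(OC)cc(OC)cc3OC)c(OC)cc2OC)c1 | intermediate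
12 | 3-[2-(3,5-dihydroxyphenoxy)-3,5-dihydroxyphenoxy]-[1,1'-biphenyl]-2,2',4,4',6,6'-hexol (CNP0210555.0, achiral) | Oc1cc(O)cc(Oc2c(O)cc(O)cc2Oc2c(O)cc(O)c(-c3c(O)cc(O)cc3O)c2O)c1 | target

**Total step count:** 6. **Longest linear sequence:** 6 (1 → 3 → 5 → 6 → 8 → 11 → 12).

**Three steps most likely to fail**

**Step 5** forms a tetra-ortho-oxygenated biaryl on a very electron-rich phenol. The risks are oxidation of 8, attack at the aryloxy-bearing ortho carbon, and sluggish ligand coupling.

The fallback sets out from 8 and comes back at 12. The roles of the two rings are swapped: the ring C phenol is oxidised instead of placing ring D on lead.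
- Constant-current electrolysis is run on 8 with 9 (3 equiv) in HFIP/MeOH, with Bu3MeN O3SOMe as electrolyte, a boron-doped diamond anode, an undivided cell and 50 °C.
- This takes 8 to its phenoxyl/phenoxenium stage, and 9 attacks it as an ordinary nucleophile. The reaction type is an anodic dehydrogenative phenol–arene cross-coupling.
- Attack ortho to the OH gives 11 itself. Attack para to the OH gives the isomer 3-[2-(3,5-dimethoxyphenoxy)-3,5-dimethoxyphenoxy]-2,2',4',6,6'-pentamethoxy-[1,1'-biphenyl]-4-ol F1.
- The two free C–H positions of ring C become equivalent once all three of its oxygens are OH. The mixture therefore needs no separation, and BBr3 as in step 6 converts both isomers into 12.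

**Step 6** requires ninefold demethylation and gives an air-sensitive, very polar decaphenol. The risks are incomplete cleavage and loss on isolation.

The fallback sets out from 11 and comes back at 12. It is a protecting-group relay, so the free phenol is never isolated from the BBr3 mixture.
- The crude product of the BBr3 treatment is peracetylated at once (Ac2O, pyridine, rt). This gives 3-[2-(3,5-diacetoxyphenoxy)-3,5-diacetoxyphenoxy]-[1,1'-biphenyl]-2,2',4,4',6,6'-hexayl hexaacetate F2.
- The decaacetate F2 is stable to air and silica and separates cleanly from partly methylated material.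
- Pure F2 is then cleaved under argon with catalytic NaOMe in MeOH (Zemplén transesterification), followed by neutralisation with acidic resin, to give 12.

**Step 3** is a copper coupling of an ortho-aryloxy phenol with a bromide that has two ortho substituents.

The fallback sets out from 5 and comes back at 6. Copper catalysis is replaced by an uncatalysed addition–elimination (SNAr).
- 3,5-Dimethoxybenzaldehyde is fluorinated with F-TEDA-BF4 (1-chloromethyl-4-fluoro-1,4-diazoniabicyclo[2.2.2]octane bis(tetrafluoroborate)) in MeCN to give 2-fluoro-3,5-dimethoxybenzaldehyde F3.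
- The potassium phenoxide of 5 (K2CO3, DMF, 120 °C) displaces the fluoride ortho to the formyl group through a Meisenheimer adduct, giving 6.

**Further compounds**
F1 | step 5 | 3-[2-(3,5-dimethoxyphenoxy)-3,5-dimethoxyphenoxy]-2,2',4',6,6'-pentamethoxy-[1,1'-biphenyl]-4-ol | COc1cc(OC)cc(Oc2c(OC)cc(OC)cc2Oc2c(O)cc(OC)c(-c3c(OC)cc(OC)cc3OC)c2OC)c1
F2 | step 6 | 3-[2-(3,5-diacetoxyphenoxy)-3,5-diacetoxyphenoxy]-[1,1'-biphenyl]-2,2',4,4',6,6'-hexayl hexaacetate (decaacetate of 12) | CC(=O)Oc1cc(OC(C)=O)cc(Oc2c(OC(C)=O)cc(OC(C)=O)cc2Oc2c(OC(C)=O)cc(OC(C)=O)c(-c3c(OC(C)=O)cc(OC(C)=O)cc3OC(C)=O)c2OC(C)=O)c1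
F3 | step 3 | 2-fluoro-3,5-dimethoxybenzaldehyde | COc1cc(C=O)c(F)c(OC)c1
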